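**Plan**

- Retrosynthesis: the 7-OH is traced back to a MOM ether. The dimethylpyran on ring B is cut at its two C2''–CH3 bonds and its O–C2'' bond, which leads back to a coumarin lactone. Ring C is cut at O1–C2 and C3–OH (oxidative cyclisation of a chalcone), the chalcone at its Cα=Cβ bond, ring A at its two aryl–prenyl bonds, and the coumarin at its C7–CHO bond.
- Forward: the acetophenone of ring A is doubly C-prenylated and protected. The coumarin comes intact from umbelliferone and is formylated at C7. Claisen–Schmidt condensation and Algar–Flynn–Oyamada oxidation, run in one flask, join the halves and close ring C. The 2,2-dimethyl-2H-pyran ring is closed last.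
- Enabling feature: pyran carbon C2'' carries two methyl groups and the aryl ether oxygen. A lactone carbonyl ends up with exactly this pattern after taking up two methyl nucleophiles and re-closing, and umbelliferone fixes the 7-substitution of the coumarin.
- Stereochemistry: the target has no stereocentre. The cis ring alkene C3''=C4'' is inherited from the coumarin; the transient trans-dihydroflavonol is racemic and is dehydrogenated in the same flask.

Key step: step 7

Remark: 2',4',6'-trihydroxyacetophenone is taken as a purchasable starting material. Species formed in aqueous alkali are written as neutral acids although they are present as salts, and racemic intermediates are drawn as one enantiomer.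

**Route**

Step 1
Reactants: 1 umbelliferone (7-hydroxy-2H-chromen-2-one)
Product: 2 2-oxo-2H-chromen-7-yl trifluoromethanesulfonate
Conditions: Tf2O (1.2 equiv), pyridine, CH2Cl2, 0 °C to rt
Reagents that add atoms: trifluoromethanesulfonic anhydride, O=S(=O)(OS(=O)(=O)C(F)(F)F)C(F)(F)F
Why: O-sulfonylation of the phenol (aryl triflate formation) is fast, leaves the lactone untouched and turns C7 into a site for palladium-catalysed carbonylation.

Step 2
Reactants: 2 2-oxo-2H-chromen-7-yl trifluoromethanesulfonate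
Product: 3 2-oxo-2H-chromene-7-carbaldehyde
Conditions: Pd(OAc)2 (5 mol %), dppp, CO (1 atm), Et3SiH, Et3N, DMF, 70 °C
Reagents that add atoms: carbon monoxide, [C-]#[O+]
Why: Palladium-catalysed reductive carbonylation (formylation) of an aryl triflate: oxidative addition to zerovalent palladium, CO insertion and hydride transfer from the silane to the aroylpalladium species should release the aldehyde, the electron-poor triflate being a good substrate and the lactone inert.

Step 3
Reactants: 4 1-(2,4,6-trihydroxyphenyl)ethan-1-one (2',4',6'-trihydroxyacetophenone); 5 prenyl bromide (1-bromo-3-methylbut-2-ene)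
Product: 6 1-[2,4,6-trihydroxy-3,5-bis(3-methylbut-2-en-1-yl)phenyl]ethan-1-one
Conditions: prenyl bromide (2.2 equiv), KOH (10% aq.), 0 °C to rt, N2
Reagents that add atoms: prenyl bromide (5), CC(C)=CCBr
Why: C-alkylation of the ambident phloroacetophenone anion in water, the classical double C-prenylation of acylphloroglucinols, should place prenyl groups on the only two free ring carbons (C3 and C5), the protic medium favouring carbon over oxygen attack; mono- and over-alkylated material is removed by chromatography.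

Step 4
Reactants: 6 1-[2,4,6-trihydroxy-3,5-bis(3-methylbut-2-en-1-yl)phenyl]ethan-1-one
Product: 7 1-[2-hydroxy-4,6-bis(methoxymethoxy)-3,5-bis(3-methylbut-2-en-1-yl)phenyl]ethan-1-one
Conditions: MOMCl (2.4 equiv), i-Pr2NEt, CH2Cl2, 0 °C to rt
Reagents that add atoms: chloromethyl methyl ether, COCCl
Why: Williamson-type O-alkylation with MOMCl protects the 4-OH and one of the two equivalent ortho hydroxyls, while the last hydroxyl is held in a hydrogen bond to the acetyl carbonyl and should stay free, as is usual for phloroacetophenones treated with about two equivalents of MOMCl.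

Step 5
Reactants: 7 1-[2-hydroxy-4,6-bis(methoxymethoxy)-3,5-bis(3-methylbut-2-en-1-yl)phenyl]ethan-1-one; 3 2-oxo-2H-chromene-7-carbaldehyde
Product: 11 3-hydroxy-5,7-bis(methoxymethoxy)-6,8-bis(3-methylbut-2-en-1-yl)-2-(2-oxo-2H-chromen-7-yl)-4H-chromen-4-one, via coumarinic acid chalcone 8 (not isolated), via ring-opened trans-dihydroflavonol 9 (not isolated), via ring-opened flavonol acid 10 (not isolated)
Conditions: KOH (40% aq.), EtOH, rt, dark, N2; then MeOH, 0 °C, H2O2 (30% aq.), 0 °C to rt; then 1 M HCl to pH 3, 0 °C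
Reagents that add atoms: hydrogen peroxide, OO
Why: One-pot Claisen–Schmidt condensation and Algar–Flynn–Oyamada oxidation: the methyl ketone enolate adds to the non-enolisable aldehyde and E1cB dehydration gives the (E)-chalcone, whose lactone is held open by hydroxide as the (Z)-coumarinate 8; hydroperoxide then attacks the enone, the 2'-phenoxide closes ring C at the benzylic carbon (6-endo) to the trans-3-hydroxyflavanone 9, excess peroxide dehydrogenates it to the flavonol 10, and acidification re-closes the lactone, the prenyl olefins and the open carboxylate being inert to nucleophilic peroxide and the MOM ethers stable to base.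

Step 6
Reactants: 11 3-hydroxy-5,7-bis(methoxymethoxy)-6,8-bis(3-methylbut-2-en-1-yl)-2-(2-oxo-2H-chromen-7-yl)-4H-chromen-4-one
Product: 12 3,5-dihydroxy-7-(methoxymethoxy)-6,8-bis(3-methylbut-2-en-1-yl)-2-(2-oxo-2H-chromen-7-yl)-4H-chromen-4-one
Conditions: HCl (0.2 M in MeOH), THF, 0 °C to rt, stopped at mono-cleavage
Reagents that add atoms: none
Why: Acid-catalysed acetal exchange: the 5-O-MOM ether peri to the C4 carbonyl should go first because the departing phenol is stabilised by its hydrogen bond to that carbonyl (the chelation effect behind selective 5-O-deprotection of flavones), so brief exposure to dilute methanolic HCl should spare the 7-O-MOM ether, the prenyl groups and the lactone.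

Step 7
Reactants: 12 3,5-dihydroxy-7-(methoxymethoxy)-6,8-bis(3-methylbut-2-en-1-yl)-2-(2-oxo-2H-chromen-7-yl)-4H-chromen-4-one; 13 methylmagnesium bromide
Product: 16 2-(2,2-dimethyl-2H-chromen-7-yl)-3,5-dihydroxy-7-(methoxymethoxy)-6,8-bis(3-methylbut-2-en-1-yl)-4H-chromen-4-one, via (Z)-enone phenol 14 (not isolated), via (Z)-tertiary allylic alcohol 15 (not isolated)
Conditions: MeMgBr (8 equiv), THF, −20 °C to rt; sat. aq. NH4Cl; then PPTS (cat.), CH2Cl2, rt
Reagents that add atoms: methylmagnesium bromide (13), C[Mg]Br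
Why: The first two equivalents of MeMgBr convert the 3- and 5-hydroxyls into a bis(bromomagnesium) chelate around the C4 carbonyl, which makes that vinylogous ester a vinylogous carboxylate and leaves the coumarin lactone as the only electrophilic carbonyl. The hard methyl nucleophile then adds 1,2 to the lactone, the ring opens to the (Z)-enone phenoxide 14, and a second 1,2-addition gives the tertiary allylic alkoxide 15, so both C2''–CH3 bonds are made. Buffered acid (NH4Cl work-up, then catalytic PPTS) ionises the tertiary allylic alcohol to an aryl-conjugated allyl cation that the ortho phenol captures at the dimethyl-bearing terminus; this forms the O–C2'' bond in a 6-endo closure, equivalent to an oxa-6π electrocyclisation of the ortho-quinone methide, with the cis alkene from the lactone holding the two ends together. The closest known reaction is the conversion of simple coumarins into 2,2-dimethyl-2H-chromenes by methyl Grignard or methyllithium addition followed by acid cyclisation. No stereocentre is created; the selectivities needed are lactone over C4 carbonyl (secured by the dianionic chelate), 1,2 over 1,4 addition (favoured by the methyl reagent and low temperature) and pyran closure without cyclisation of the ortho-prenyl phenols or loss of the MOM ether (secured by the mildness of PPTS).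

Step 8
Reactants: 16 2-(2,2-dimethyl-2H-chromen-7-yl)-3,5-dihydroxy-7-(methoxymethoxy)-6,8-bis(3-methylbut-2-en-1-yl)-4H-chromen-4-one
Product: 17 2-(2,2-dimethyl-2H-chromen-7-yl)-3,5,7-trihydroxy-6,8-bis(3-methylbut-2-en-1-yl)-4H-chromen-4-one
Conditions: HCl (1 M in MeOH), rt to 40 °C
Reagents that add atoms: none
Why: Acid-catalysed methanolysis of the MOM acetal: the 7-O-MOM ether, twisted out of conjugation by its two ortho prenyl groups, should cleave under dilute methanolic HCl at mild temperature, conditions that prenylated flavonoids and their 2,2-dimethylchromene rings normally tolerate, the flavonol substituent para to the chromene benzylic carbon further disfavouring protonation of the ring alkene.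

**Compound list**

1 | umbelliferone (7-hydroxy-2H-chromen-2-one) | O=c1ccc2ccc(O)cc2o1 | starting material
2 | 2-oxo-2H-chromen-7-yl trifluoromethanesulfonate | O=c1ccc2ccc(OS(=O)(=O)C(F)(F)F)cc2o1 | intermediate
3 | 2-oxo-2H-chromene-7-carbaldehyde | O=Cc1ccc2ccc(=O)oc2c1 | intermediate
4 | 1-(2,4,6-trihydroxyphenyl)ethan-1-one (2',4',6'-trihydroxyacetophenone) | CC(=O)c1c(O)cc(O)cc1O | starting material
5 | prenyl bromide (1-bromo-3-methylbut-2-ene) | CC(C)=CCBr | starting material
6 | 1-[2,4,6-trihydroxy-3,5-bis(3-methylbut-2-en-1-yl)phenyl]ethan-1-one | CC(=O)c1c(O)c(CC=C(C)C)c(O)c(CC=C(C)C)c1O | intermediate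
7 | 1-[2-hydroxy-4,6-bis(methoxymethoxy)-3,5-bis(3-methylbut-2-en-1-yl)phenyl]ethan-1-one | CC(=O)c1c(O)c(CC=C(C)C)c(OCOC)c(CC=C(C)C)c1OCOC | intermediate
8 | (2Z)-3-{2-hydroxy-4-[(1E)-3-[2-hydroxy-4,6-bis(methoxymethoxy)-3,5-bis(3-methylbut-2-en-1-yl)phenyl]-3-oxoprop-1-en-1-yl]phenyl}prop-2-enoic acid (ring-opened chalcone, not isolated) | OC(=O)/C=C\c1ccc(/C=C/C(=O)c2c(O)c(CC=C(C)C)c(OCOC)c(CC=C(C)C)c2OCOC)cc1O | intermediate
9 | (2Z)-3-{2-hydroxy-4-[(2R*,3R*)-3-hydroxy-5,7-bis(methoxymethoxy)-6,8-bis(3-methylbut-2-en-1-yl)-4-oxo-3,4-dihydro-2H-chromen-2-yl]phenyl}prop-2-enoic acid (racemic trans, one enantiomer drawn, not isolated) | O=C1[C@H](O)[C@@H](c3ccc(/C=C\C(O)=O)c(O)c3)Oc2c(CC=C(C)C)c(OCOC)c(CC=C(C)C)c(OCOC)c12 | intermediate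
10 | (2Z)-3-{2-hydroxy-4-[3-hydroxy-5,7-bis(methoxymethoxy)-6,8-bis(3-methylbut-2-en-1-yl)-4-oxo-4H-chromen-2-yl]phenyl}prop-2-enoic acid (ring-opened flavonol, not isolated) | OC(=O)/C=C\c1ccc(-c2oc3c(CC=C(C)C)c(OCOC)c(CC=C(C)C)c(OCOC)c3c(=O)c2O)cc1O | intermediate
11 | 3-hydroxy-5,7-bis(methoxymethoxy)-6,8-bis(3-methylbut-2-en-1-yl)-2-(2-oxo-2H-chromen-7-yl)-4H-chromen-4-one | COCOc1c(CC=C(C)C)c(OCOC)c2c(=O)c(O)c(-c3ccc4ccc(=O)oc4c3)oc2c1CC=C(C)C | intermediate
12 | 3,5-dihydroxy-7-(methoxymethoxy)-6,8-bis(3-methylbut-2-en-1-yl)-2-(2-oxo-2H-chromen-7-yl)-4H-chromen-4-one | COCOc1c(CC=C(C)C)c(O)c2c(=O)c(O)c(-c3ccc4ccc(=O)oc4c3)oc2c1CC=C(C)C | intermediate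
13 | methylmagnesium bromide | C[Mg]Br | starting material
14 | 3,5-dihydroxy-2-{3-hydroxy-4-[(1Z)-3-oxobut-1-en-1-yl]phenyl}-7-(methoxymethoxy)-6,8-bis(3-methylbut-2-en-1-yl)-4H-chromen-4-one (not isolated) | COCOc1c(CC=C(C)C)c(O)c2c(=O)c(O)c(-c3ccc(/C=C\C(C)=O)c(O)c3)oc2c1CC=C(C)C | intermediate
15 | 3,5-dihydroxy-2-{3-hydroxy-4-[(1Z)-3-hydroxy-3-methylbut-1-en-1-yl]phenyl}-7-(methoxymethoxy)-6,8-bis(3-methylbut-2-en-1-yl)-4H-chromen-4-one (not isolated) | COCOc1c(CC=C(C)C)c(O)c2c(=O)c(O)c(-c3ccc(/C=C\C(C)(C)O)c(O)c3)oc2c1CC=C(C)C | intermediate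
16 | 2-(2,2-dimethyl-2H-chromen-7-yl)-3,5-dihydroxy-7-(methoxymethoxy)-6,8-bis(3-methylbut-2-en-1-yl)-4H-chromen-4-one | COCOc1c(CC=C(C)C)c(O)c2c(=O)c(O)c(-c3ccc4c(c3)OC(C)(C)C=C4)oc2c1CC=C(C)C | intermediate
17 | 2-(2,2-dimethyl-2H-chromen-7-yl)-3,5,7-trihydroxy-6,8-bis(3-methylbut-2-en-1-yl)-4H-chromen-4-one | CC(C)=CCc1c(O)c(CC=C(C)C)c2oc(-c3ccc4c(c3)OC(C)(C)C=C4)c(O)c(=O)c2c1O | target

**Step count and risks**

Total steps: 8. Longest linear sequence: 6 steps (4 → 6 → 7 → 11 → 12 → 16 → 17; the branch from 1 through 2 and 3 is equally long).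

Steps most likely to fail:

1. Step 7. What may go wrong: competing methyl addition at the C4 carbonyl of the flavonolate, conjugate addition at the β-carbon of the lactone, or stalling of the second addition because the magnesium salt precipitates. Fallback: the lactone-to-chromene conversion is moved to the aldehyde stage, where it is the known reaction on a simple coumarin. Setting out from 3, acetalisation (HC(OMe)3, TsOH cat., MeOH) should give 7-(dimethoxymethyl)-2H-chromen-2-one F1. MeMgBr in THF followed by aqueous HCl, which closes the pyran ring and hydrolyses the acetal, should give 2,2-dimethyl-2H-chromene-7-carbaldehyde F2. Claisen–Schmidt condensation of F2 with 7 (KOH, EtOH) should give (2E)-3-(2,2-dimethyl-2H-chromen-7-yl)-1-[2-hydroxy-4,6-bis(methoxymethoxy)-3,5-bis(3-methylbut-2-en-1-yl)phenyl]prop-2-en-1-one F3. Algar–Flynn–Oyamada oxidation (H2O2, NaOH, MeOH) should give 2-(2,2-dimethyl-2H-chromen-7-yl)-3-hydroxy-5,7-bis(methoxymethoxy)-6,8-bis(3-methylbut-2-en-1-yl)-4H-chromen-4-one F4. Methanolic HCl then removes both MOM ethers and the route is rejoined at 17.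

2. Step 5. What may go wrong: ring closure through the α-carbon (5-exo) towards the aurone skeleton, which a 6'-alkoxy group favours, or stalling at the dihydroflavonol stage. Fallback: the phenol is masked so that the epoxide can be isolated and cyclised under acid, where only the benzylic carbon is attacked. Setting out from 7, MOMCl and NaH in DMF should give 1-[2,4,6-tris(methoxymethoxy)-3,5-bis(3-methylbut-2-en-1-yl)phenyl]ethan-1-one F5. Condensation with 3 (KOH, EtOH, then acidification) should give (2E)-3-(2-oxo-2H-chromen-7-yl)-1-[2,4,6-tris(methoxymethoxy)-3,5-bis(3-methylbut-2-en-1-yl)phenyl]prop-2-en-1-one F6. Weitz–Scheffer epoxidation (H2O2, NaOH, MeOH, then acidification) should give racemic [(2R*,3S*)-3-(2-oxo-2H-chromen-7-yl)oxiran-2-yl][2,4,6-tris(methoxymethoxy)-3,5-bis(3-methylbut-2-en-1-yl)phenyl]methanone F7. Dilute methanolic HCl should remove the two MOM ethers flanking the carbonyl and close ring C by 6-endo opening of the epoxide, giving racemic trans-3,5-dihydroxy-7-(methoxymethoxy)-6,8-bis(3-methylbut-2-en-1-yl)-2-(2-oxo-2H-chromen-7-yl)-2,3-dihydro-4H-chromen-4-one F8. Dehydrogenation of F8 with alkaline H2O2 (the oxidation half of the Algar–Flynn–Oyamada sequence, now without a ring-closure choice) returns to the route at 12.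

3. Step 6. What may go wrong: cleavage of both MOM ethers at similar rates, since the 7-O-MOM group is itself activated by its two ortho substituents. Fallback: differentiation is moved from the cleavage to the alkylation. Setting out from 11, complete deprotection (3 M HCl, MeOH, 50 °C) should give 3,5,7-trihydroxy-6,8-bis(3-methylbut-2-en-1-yl)-2-(2-oxo-2H-chromen-7-yl)-4H-chromen-4-one F9. Mono-alkylation of its most acidic 7-hydroxyl (MOMCl, 1.05 equiv, K2CO3, acetone, 0 °C) returns to the route at 12.

**Further compounds**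

F1 | step 7 | 7-(dimethoxymethyl)-2H-chromen-2-one | COC(OC)c1ccc2ccc(=O)oc2c1
F2 | step 7 | 2,2-dimethyl-2H-chromene-7-carbaldehyde | CC1(C)C=Cc2ccc(C=O)cc2O1
F3 | step 7 | (2E)-3-(2,2-dimethyl-2H-chromen-7-yl)-1-[2-hydroxy-4,6-bis(methoxymethoxy)-3,5-bis(3-methylbut-2-en-1-yl)phenyl]prop-2-en-1-one | O=C(/C=C/c1ccc2c(c1)OC(C)(C)C=C2)c1c(O)c(CC=C(C)C)c(OCOC)c(CC=C(C)C)c1OCOC
F4 | step 7 | 2-(2,2-dimethyl-2H-chromen-7-yl)-3-hydroxy-5,7-bis(methoxymethoxy)-6,8-bis(3-methylbut-2-en-1-yl)-4H-chromen-4-one | COCOc1c(CC=C(C)C)c(OCOC)c2c(=O)c(O)c(-c3ccc4c(c3)OC(C)(C)C=C4)oc2c1CC=C(C)C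
F5 | step 5 | 1-[2,4,6-tris(methoxymethoxy)-3,5-bis(3-methylbut-2-en-1-yl)phenyl]ethan-1-one | CC(=O)c1c(OCOC)c(CC=C(C)C)c(OCOC)c(CC=C(C)C)c1OCOC
F6 | step 5 | (2E)-3-(2-oxo-2H-chromen-7-yl)-1-[2,4,6-tris(methoxymethoxy)-3,5-bis(3-methylbut-2-en-1-yl)phenyl]prop-2-en-1-one | O=C(/C=C/c1ccc2ccc(=O)oc2c1)c1c(OCOC)c(CC=C(C)C)c(OCOC)c(CC=C(C)C)c1OCOC
F7 | step 5 | racemic [(2R*,3S*)-3-(2-oxo-2H-chromen-7-yl)oxiran-2-yl][2,4,6-tris(methoxymethoxy)-3,5-bis(3-methylbut-2-en-1-yl)phenyl]methanone (trans, one enantiomer drawn) | O=C(c1c(OCOC)c(CC=C(C)C)c(OCOC)c(CC=C(C)C)c1OCOC)[C@@H]2O[C@H]2c3ccc4ccc(=O)oc4c3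
F8 | step 5 | racemic (2R*,3R*)-3,5-dihydroxy-7-(methoxymethoxy)-6,8-bis(3-methylbut-2-en-1-yl)-2-(2-oxo-2H-chromen-7-yl)-2,3-dihydro-4H-chromen-4-one (trans, one enantiomer drawn) | O=C1[C@H](O)[C@@H](c2ccc3ccc(=O)oc3c2)Oc2c(CC=C(C)C)c(OCOC)c(CC=C(C)C)c(O)c12
F9 | step 6 | 3,5,7-trihydroxy-6,8-bis(3-methylbut-2-en-1-yl)-2-(2-oxo-2H-chromen-7-yl)-4H-chromen-4-one | CC(C)=CCc1c(O)c(CC=C(C)C)c2oc(-c3ccc4ccc(=O)oc4c3)c(O)c(=O)c2c1O
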